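**Retrosynthetic overview**

- Gancaonin J is cut at the (C=O)–CH2 bond of the propanone chain, giving a MOM-protected ring-A Weinreb amide and the Grignard reagent from MOM-protected 4-(2-bromoethyl)phenol (ring B is bought).
- Feature the strategy rests on: in ring A the oxygens on C2' and C4' alternate with the carbon-bearing C1', C3' and C5', and C6' is an unsubstituted CH. Ring A is therefore the folded form of a poly-β-carbonyl chain: ester-activated C1' methylene, C2' and C4' ketones, C6' at the aldehyde level.
- Ring A (the only ring made) is opened at C1'–C6' by an aldol disconnection to a methyl 3,5-dioxo ester that carries both prenyl groups on C3' and C5' and has C6' masked as a dimethyl acetal. Acid unmasks C6'; the carbon–carbon closure and aromatisation then run in the same pot under carbonate in methanol.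
- The chain is cut at C3'–C4': γ-acylation of the dianion of γ-prenylated methyl acetoacetate by the Weinreb amide of α-prenylated 3,3-dimethoxypropanoic acid. Both prenyl groups enter by enolate alkylation with prenyl bromide.

Key step: step 5

Remark: the target has no stereocentre; the sp3 centres of 7, 8, 10 and 11 are carried as racemic or epimeric mixtures because they become sp2 carbons of ring A in step 5. Locants C1'–C6' denote the ring-A carbons of the target and the chain carbons that become them.

**Route**

Step 1
Reactants: 1 methyl acetoacetate; 2 prenyl bromide (1-bromo-3-methylbut-2-ene)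
Product: 4 methyl 7-methyl-3-oxooct-6-enoate, via dilithium dianion of methyl acetoacetate 3 (not isolated)
Conditions: LiN(i-Pr)2 (2.1 equiv), THF, 0 °C; then 2, 0 °C to rt; 1 M HCl quench
Reagents that add atoms: none
Why: γ-Alkylation of a β-keto ester dianion: the terminal carbanion is the more basic and more nucleophilic site and should displace the allylic bromide at its primary carbon (SN2), leaving C2 untouched.

Step 2
Reactants: 5 methyl 3,3-dimethoxypropanoate; 2 prenyl bromide
Product: 7 methyl 2-(dimethoxymethyl)-5-methylhex-4-enoate (racemic), via lithium ester enolate 6 (not isolated)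
Conditions: LiN(i-Pr)2 (1.05 equiv), THF, −78 °C; then 2, DMPU, −78 to −40 °C
Reagents that add atoms: none
Why: Ester enolate alkylation (SN2): at −78 °C loss of methoxide from the β,β-dimethoxy enolate should stay slow while the reactive allylic bromide traps it at carbon; the new α-centre forms racemic and later becomes the sp2 carbon C5'.

Step 3
Reactants: 7 methyl 2-(dimethoxymethyl)-5-methylhex-4-enoate
Product: 8 2-(dimethoxymethyl)-N-methoxy-N,5-dimethylhex-4-enamide (racemic)
Conditions: MeNHOMe·HCl (1.5 equiv), i-PrMgCl (3.0 equiv), THF, −20 to 0 °C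
Reagents that add atoms: N,O-dimethylhydroxylamine hydrochloride, CNOC.Cl
Why: Weinreb amide formation by aminolysis of the ester with the chloromagnesium amide made in the flask, a weakly basic nucleophile that should not enolise the α-CH next to the acetal.

Step 4
Reactants: 4 methyl 7-methyl-3-oxooct-6-enoate; 8 2-(dimethoxymethyl)-N-methoxy-N,5-dimethylhex-4-enamide
Product: 10 methyl 6-(dimethoxymethyl)-9-methyl-4-(3-methylbut-2-enyl)-3,5-dioxodec-8-enoate (mixture of diastereomers and enol tautomers), via dilithium dianion of the keto ester 9 (not isolated)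
Conditions: 4 (1.3 equiv), LiN(i-Pr)2 (2.7 equiv), THF, −78 to 0 °C; then 8 (1.0 equiv), −78 to −10 °C; AcOH, −78 °C; crude product used directly
Reagents that add atoms: none
Why: C-Acylation of a β-keto ester dianion at its γ-carbon by a Weinreb amide, forming C3'–C4': the chelated tetrahedral adduct should persist until the acidic quench, so the acidic 3,5-dioxo ester never meets the dianion and no second addition occurs; the two new centres are epimerisable and are not controlled.

Step 5
Reactants: 10 methyl 6-(dimethoxymethyl)-9-methyl-4-(3-methylbut-2-enyl)-3,5-dioxodec-8-enoate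
Product: 12 methyl 2,4-dihydroxy-3,5-bis(3-methylbut-2-enyl)benzoate, via keto aldehyde 11 (not isolated)
Conditions: 1 M aq HCl, THF, rt; then K2CO3, MeOH, rt to 40 °C; then 1 M aq HCl to pH 4, 0 °C
Reagents that add atoms: none
Why: Aqueous acid should hydrolyse the β-keto dimethyl acetal to the C6' aldehyde 11 (largely its hydroxymethylene tautomer); after the switch to carbonate in methanol the enolate of the C1' methylene, activated by the ester and the C2' ketone, adds to the C6' formyl carbon, and loss of water across C1'–C6' followed by enolisation of the C2' and C4' ketones gives the benzene ring, which cannot revert. The closest known reaction type is the biomimetic intramolecular aldol condensation–aromatisation of 3,5,7-tricarbonyl esters to β-resorcylates under weakly basic conditions. Ring A closes in a 6-(enolexo)-exo-trig aldol with respect to the ester enolate, the only carbon–carbon aldol of this chain that gives a five- or six-membered ring. No stereocentre is created, and the two epimerisable centres of 10 (C3' and C5') become sp2. The step needs carbon closure over oxygen closure and aldol over Claisen closure: enol-oxygen attack on C6' gives a 4-pyranone that methoxide should reopen at its unsubstituted C6', so that by-path drains back into the aldol, whereas attack of C5' on the ester would give a ring with a quaternary C5' that cannot aromatise and calls for stronger alkoxide base than carbonate in methanol. The positions of both prenyl groups are fixed by the chain at C3' and C5' and do not depend on any ring selectivity.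

Step 6
Reactants: 12 methyl 2,4-dihydroxy-3,5-bis(3-methylbut-2-enyl)benzoate
Product: 14 methyl 2,4-bis(methoxymethoxy)-3,5-bis(3-methylbut-2-enyl)benzoate, via disodium bis-phenoxide 13 (not isolated)
Conditions: NaH (2.5 equiv), DMF, 0 °C; then MOMCl (2.5 equiv), 0 °C to rt
Reagents that add atoms: chloromethyl methyl ether (MOMCl), COCCl
Why: O-Alkylation of the sodium phenoxides (Williamson-type acetal formation): full deprotonation with NaH breaks the hydrogen bond between the C2' hydroxyl and the ester, so both hindered phenols should be capped.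

Step 7
Reactants: 14 methyl 2,4-bis(methoxymethoxy)-3,5-bis(3-methylbut-2-enyl)benzoate
Product: 15 N-methoxy-2,4-bis(methoxymethoxy)-N-methyl-3,5-bis(3-methylbut-2-enyl)benzamide
Conditions: MeNHOMe·HCl (3 equiv), i-PrMgCl (6 equiv), THF, −20 °C to rt
Reagents that add atoms: N,O-dimethylhydroxylamine hydrochloride, CNOC.Cl
Why: Weinreb amide formation by aminolysis of the aryl ester with the chloromagnesium amide; the ester has only one ortho substituent and no acidic proton, so the MOM ethers and prenyl groups should be untouched.

Step 8
Reactants: 16 4-(2-bromoethyl)phenol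
Product: 17 1-(2-bromoethyl)-4-(methoxymethoxy)benzene
Conditions: MOMCl, i-Pr2NEt, CH2Cl2, 0 °C to rt
Reagents that add atoms: chloromethyl methyl ether (MOMCl), COCCl
Why: MOM ether formation under amine base, which avoids a free phenoxide that could displace the bromide through the para carbon.

Step 9
Reactants: 15 N-methoxy-2,4-bis(methoxymethoxy)-N-methyl-3,5-bis(3-methylbut-2-enyl)benzamide; 17 1-(2-bromoethyl)-4-(methoxymethoxy)benzene
Product: 19 1-[2,4-bis(methoxymethoxy)-3,5-bis(3-methylbut-2-enyl)phenyl]-3-[4-(methoxymethoxy)phenyl]propan-1-one, via Grignard reagent 18 (not isolated)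
Conditions: 17 (1.6 equiv), Mg, I2 (cat.), THF, 40 °C; then 15, THF, 0 °C to rt; 1 M HCl, 0 °C
Reagents that add atoms: none
Why: Grignard formation from the primary bromide followed by Weinreb ketone synthesis: the N-methoxy chelate of the tetrahedral adduct should stop the addition at the ketone stage.

Step 10
Reactants: 19 1-[2,4-bis(methoxymethoxy)-3,5-bis(3-methylbut-2-enyl)phenyl]-3-[4-(methoxymethoxy)phenyl]propan-1-one
Product: 20 Gancaonin J (1-[2,4-dihydroxy-3,5-bis(3-methylbut-2-enyl)phenyl]-3-(4-hydroxyphenyl)propan-1-one)
Conditions: 3 M aq HCl, MeOH, 40 °C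
Reagents that add atoms: none
Why: Acid-catalysed acetal exchange of the three MOM ethers with methanol; dilute acid and moderate temperature are chosen so that the freed ortho-prenyl phenols should not add to their alkenes.

**Compound list**

1 | methyl acetoacetate | CC(=O)CC(=O)OC | starting material
2 | prenyl bromide (1-bromo-3-methylbut-2-ene) | CC(C)=CCBr | starting material
3 | dilithium dianion of methyl acetoacetate | [Li+].[Li+].COC([O-])=CC([O-])=C | intermediate
4 | methyl 7-methyl-3-oxooct-6-enoate | COC(=O)CC(=O)CCC=C(C)C | intermediate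
5 | methyl 3,3-dimethoxypropanoate | COC(CC(=O)OC)OC | starting material
6 | lithium enolate of methyl 3,3-dimethoxypropanoate | [Li+].COC(OC)C=C([O-])OC | intermediate
7 | methyl 2-(dimethoxymethyl)-5-methylhex-4-enoate (racemic) | COC(=O)C(CC=C(C)C)C(OC)OC | intermediate
8 | 2-(dimethoxymethyl)-N-methoxy-N,5-dimethylhex-4-enamide (racemic) | CON(C)C(=O)C(CC=C(C)C)C(OC)OC | intermediate
9 | dilithium dianion of methyl 7-methyl-3-oxooct-6-enoate | [Li+].[Li+].COC([O-])=CC([O-])=CCC=C(C)C | intermediate
10 | methyl 6-(dimethoxymethyl)-9-methyl-4-(3-methylbut-2-enyl)-3,5-dioxodec-8-enoate (mixture of diastereomers and enol tautomers) | COC(=O)CC(=O)C(CC=C(C)C)C(=O)C(CC=C(C)C)C(OC)OC | intermediate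
11 | methyl 6-formyl-9-methyl-4-(3-methylbut-2-enyl)-3,5-dioxodec-8-enoate (mixture of epimers and enol tautomers) | COC(=O)CC(=O)C(CC=C(C)C)C(=O)C(CC=C(C)C)C=O | intermediate
12 | methyl 2,4-dihydroxy-3,5-bis(3-methylbut-2-enyl)benzoate | COC(=O)c1cc(CC=C(C)C)c(O)c(CC=C(C)C)c1O | intermediate
13 | disodium bis-phenoxide of 12 | [Na+].[Na+].COC(=O)c1cc(CC=C(C)C)c([O-])c(CC=C(C)C)c1[O-] | intermediate
14 | methyl 2,4-bis(methoxymethoxy)-3,5-bis(3-methylbut-2-enyl)benzoate | COC(=O)c1cc(CC=C(C)C)c(OCOC)c(CC=C(C)C)c1OCOC | intermediate
15 | N-methoxy-2,4-bis(methoxymethoxy)-N-methyl-3,5-bis(3-methylbut-2-enyl)benzamide | CON(C)C(=O)c1cc(CC=C(C)C)c(OCOC)c(CC=C(C)C)c1OCOC | intermediate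
16 | 4-(2-bromoethyl)phenol | Oc1ccc(CCBr)cc1 | starting material
17 | 1-(2-bromoethyl)-4-(methoxymethoxy)benzene | COCOc1ccc(CCBr)cc1 | intermediate
18 | 2-[4-(methoxymethoxy)phenyl]ethylmagnesium bromide | COCOc1ccc(CC[Mg]Br)cc1 | intermediate
19 | 1-[2,4-bis(methoxymethoxy)-3,5-bis(3-methylbut-2-enyl)phenyl]-3-[4-(methoxymethoxy)phenyl]propan-1-one | COCOc1ccc(CCC(=O)c2cc(CC=C(C)C)c(OCOC)c(CC=C(C)C)c2OCOC)cc1 | intermediate
20 | Gancaonin J (1-[2,4-dihydroxy-3,5-bis(3-methylbut-2-enyl)phenyl]-3-(4-hydroxyphenyl)propan-1-one) | CC(C)=CCc1cc(C(=O)CCc2ccc(O)cc2)c(O)c(CC=C(C)C)c1O | target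

**Step count and risks**

Total step count: 10. Longest linear sequence: 8 steps (5 → 7 → 8 → 10 → 12 → 14 → 15 → 19 → 20; steps 2, 3, 4, 5, 6, 7, 9, 10).

The three steps most likely to fail, riskiest first, are step 5, step 4 and step 10.

First, step 5: after unmasking, closure through the enol oxygen and dehydration to the 4-pyranone may outrun carbon–carbon bond formation, and the pyranone may not reopen under carbonate in methanol; the polyanion may also cleave by retro-Claisen fragmentation. The fallback for step 5 gives up the chain folding and builds the substitution pattern on an existing arene by repeated directed ortho-metalation. It sets out from prenyl bromide 2, with bought 1,3-bis(methoxymethoxy)benzene F1 as the arene. Lithiation between the two MOM ethers (n-BuLi, THF, 0 °C), then CuBr·SMe2 and 2, should give 1,3-bis(methoxymethoxy)-2-(3-methylbut-2-enyl)benzene F2 as the mono-prenyl arene. A second lithiation ortho to a MOM ether (n-BuLi, TMEDA, then CuBr·SMe2 and 2) should give 1,3-bis(methoxymethoxy)-2,4-bis(3-methylbut-2-enyl)benzene F3 with both prenyl groups in place. A third lithiation at the last position ortho to a MOM ether, quenched with methyl chloroformate, comes back to the route at 14.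

Second, step 4: proton transfer from the α-CH of amide 8 to the dianion, followed by loss of methoxide, or slow addition because both partners are branched at the reacting carbons, may leave the acylation incomplete. The fallback for step 4 replaces acylation by aldol addition and oxidation. It sets out from 8, which i-Bu2AlH (THF, −78 °C) should reduce to 2-(dimethoxymethyl)-5-methylhex-4-enal F4 through the chelated adduct. The dianion 9 of keto ester 4 should add to this aldehyde at −78 °C and give methyl 6-(dimethoxymethyl)-5-hydroxy-9-methyl-4-(3-methylbut-2-enyl)-3-oxodec-8-enoate F5 as a mixture of diastereomers. Dess–Martin oxidation buffered with NaHCO3 in CH2Cl2 comes back to the route at 10.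

Third, step 10: once the ring-A phenols are free, acid may drive their addition to the neighbouring prenyl alkenes (closure to 2,2-dimethylchromans) before the last MOM ether has gone. The fallback for step 10 moves ring A to allyl ethers, which are removed without acid. It sets out from 12, which NaH and allyl bromide in DMF should convert to methyl 2,4-bis(prop-2-enyloxy)-3,5-bis(3-methylbut-2-enyl)benzoate F6 as the bis-allyl ether. Aminolysis with MeNHOMe·HCl and i-PrMgCl in THF should give N-methoxy-N-methyl-2,4-bis(prop-2-enyloxy)-3,5-bis(3-methylbut-2-enyl)benzamide F7 from this ester. Addition of Grignard reagent 18 should give 1-[2,4-bis(prop-2-enyloxy)-3,5-bis(3-methylbut-2-enyl)phenyl]-3-[4-(methoxymethoxy)phenyl]propan-1-one F8 as the protected ketone. HCl in MeOH then removes the ring-B MOM ether while the ring-A oxygens are still capped and should give 1-[2,4-bis(prop-2-enyloxy)-3,5-bis(3-methylbut-2-enyl)phenyl]-3-(4-hydroxyphenyl)propan-1-one F9 without chroman formation. Pd(PPh3)4 (a zerovalent palladium complex, catalytic) with morpholine in THF at rt removes both allyl groups and comes back to the route at 20.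

Further compounds

F1 | step 5 | 1,3-bis(methoxymethoxy)benzene | COCOc1cccc(OCOC)c1
F2 | step 5 | 1,3-bis(methoxymethoxy)-2-(3-methylbut-2-enyl)benzene | COCOc1cccc(OCOC)c1CC=C(C)C
F3 | step 5 | 1,3-bis(methoxymethoxy)-2,4-bis(3-methylbut-2-enyl)benzene | COCOc1ccc(CC=C(C)C)c(OCOC)c1CC=C(C)C
F4 | step 4 | 2-(dimethoxymethyl)-5-methylhex-4-enal | COC(OC)C(CC=C(C)C)C=O
F5 | step 4 | methyl 6-(dimethoxymethyl)-5-hydroxy-9-methyl-4-(3-methylbut-2-enyl)-3-oxodec-8-enoate | COC(=O)CC(=O)C(CC=C(C)C)C(O)C(CC=C(C)C)C(OC)OC
F6 | step 10 | methyl 2,4-bis(prop-2-enyloxy)-3,5-bis(3-methylbut-2-enyl)benzoate | COC(=O)c1cc(CC=C(C)C)c(OCC=C)c(CC=C(C)C)c1OCC=C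
F7 | step 10 | N-methoxy-N-methyl-2,4-bis(prop-2-enyloxy)-3,5-bis(3-methylbut-2-enyl)benzamide | CON(C)C(=O)c1cc(CC=C(C)C)c(OCC=C)c(CC=C(C)C)c1OCC=C
F8 | step 10 | 1-[2,4-bis(prop-2-enyloxy)-3,5-bis(3-methylbut-2-enyl)phenyl]-3-[4-(methoxymethoxy)phenyl]propan-1-one | COCOc1ccc(CCC(=O)c2cc(CC=C(C)C)c(OCC=C)c(CC=C(C)C)c2OCC=C)cc1
F9 | step 10 | 1-[2,4-bis(prop-2-enyloxy)-3,5-bis(3-methylbut-2-enyl)phenyl]-3-(4-hydroxyphenyl)propan-1-one | Oc1ccc(CCC(=O)c2cc(CC=C(C)C)c(OCC=C)c(CC=C(C)C)c2OCC=C)cc1
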